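## Retrosynthetic overview

1. Target ⇐ C3,C13-diol: a lipase acetylates the primary C13–OH, then the secondary C3–OH is propanoylated chemically.
2. Ten-membered carbocycle (second ring) ⇐ ring-closing metathesis at C1=C10 of an α-iodobutenolide carrying an allyl arm and a 3-methylbut-3-enyl arm; C13 then enters by Stille hydroxymethylation of the C11 iodide.
3. Butenolide (first ring) ⇐ syn-carbocupration/iodination of a γ-silyloxy ynoate (C7–C8 bond), then lactonisation.
4. C6 ⇐ catalytic asymmetric alkynylation of an enal with methyl propiolate (C6–C7); C3, the first stereocentre, ⇐ catalytic asymmetric allylation of an enal (C2–C3).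
5. The (E)-enal ⇐ Wittig reaction of two achiral building blocks.

Locants (germacrane numbering of the target): C1=C10 (Z, Me on C10), C2, C3 (S, O-propanoyl), C4=C5 (E, Me on C4), C6 (R, lactone O), C7=C11 (butenolide olefin), C8, C9; C12 = lactone C=O; C13 = CH2OAc on C11.

Assumption: the (S)-BINOL/Ti(OiPr)4 and (S,S)-ProPhenol/Me2Zn catalysts are taken to attack the Si face of their aldehydes; if Mosher analysis of the allylation or alkynylation product shows the opposite, the antipodal ligand is used.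

## Route

Step 1
Reactants: 1 2-(tert-butyldimethylsilyloxy)acetaldehyde; 2 2-(triphenylphosphoranylidene)propanal
Product: 3 (2E)-4-(tert-butyldimethylsilyloxy)-2-methylbut-2-enal
Conditions: toluene, 90 °C, 16 h
Reagents that add atoms: none
Why: Wittig olefination with a formyl-stabilised ylide reacts once with the unhindered aldehyde and gives the (E)-trisubstituted enal.

Step 2
Reactants: 3 (2E)-4-(tert-butyldimethylsilyloxy)-2-methylbut-2-enal; 4 allyltributylstannane
Product: 5 (4S,5E)-7-(tert-butyldimethylsilyloxy)-5-methylhepta-1,5-dien-4-ol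
Conditions: (S)-BINOL (20 mol%), Ti(OiPr)4 (10 mol%), 4 Å MS, CH2Cl2, −20 °C, 72 h; aq NaHCO3
Reagents that add atoms: none
Why: Keck asymmetric allylation, in which the BINOL–titanium Lewis acid directs 1,2-addition of the allylstannane to the Si face of the enal and so sets C3 as S by asymmetric catalysis.

Step 3
Reactants: 5 (4S,5E)-7-(tert-butyldimethylsilyloxy)-5-methylhepta-1,5-dien-4-ol
Product: 6 (4S,5E)-4,7-bis(tert-butyldimethylsilyloxy)-5-methylhepta-1,5-diene
Conditions: TBSCl, imidazole, DMF, rt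
Reagents that add atoms: tert-butyldimethylsilyl chloride, CC(C)(C)[Si](C)(C)Cl
Why: Standard silylation of the secondary allylic alcohol masks C3–OH for the organometallic steps that follow.

Step 4
Reactants: 6 (4S,5E)-4,7-bis(tert-butyldimethylsilyloxy)-5-methylhepta-1,5-diene
Product: 7 (2E,4S)-4-(tert-butyldimethylsilyloxy)-3-methylhepta-2,6-dien-1-ol
Conditions: PPTS (0.2 equiv), MeOH, 0 °C → rt
Reagents that add atoms: none
Why: Acid-catalysed methanolysis cleaves the unhindered primary allylic silyl ether much faster than the hindered secondary one.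

Step 5
Reactants: 7 (2E,4S)-4-(tert-butyldimethylsilyloxy)-3-methylhepta-2,6-dien-1-ol
Product: 8 (2E,4S)-4-(tert-butyldimethylsilyloxy)-3-methylhepta-2,6-dienal
Conditions: MnO2 (15 equiv), CH2Cl2, rt
Reagents that add atoms: none
Why: Allylic oxidation with MnO2 is neutral and heterogeneous, so the silyl ether and the E geometry are untouched.

Step 6
Reactants: 8 (2E,4S)-4-(tert-butyldimethylsilyloxy)-3-methylhepta-2,6-dienal; 9 methyl propiolate
Product: 10 methyl (4R,5E,7S)-7-(tert-butyldimethylsilyloxy)-4-hydroxy-6-methyldeca-5,9-dien-2-ynoate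
Conditions: (S,S)-ProPhenol (20 mol%), Me2Zn (3 equiv), Ph3P=O (40 mol%), 9 (3 equiv), toluene, 0 °C, 48 h; aq NH4Cl
Reagents that add atoms: none
Why: Trost zinc–ProPhenol asymmetric alkynylation delivers the zinc acetylide of 9 to the Si face of the enal in a 1,2-addition, setting C6 as R under catalyst control because the C3 centre is remote.

Step 7
Reactants: 10 methyl (4R,5E,7S)-7-(tert-butyldimethylsilyloxy)-4-hydroxy-6-methyldeca-5,9-dien-2-ynoate
Product: 11 methyl (4R,5E,7S)-7-(tert-butyldimethylsilyloxy)-6-methyl-4-(triethylsilyloxy)deca-5,9-dien-2-ynoate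
Conditions: TESCl, imidazole, CH2Cl2, 0 °C
Reagents that add atoms: triethylsilyl chloride, CC[Si](Cl)(CC)CC
Why: Silylation with the more labile triethylsilyl group keeps the alkoxide out of the cuprate step and can later be removed beside the TBS ether.

Step 8
Reactants: 12 4-bromo-2-methylbut-1-ene
Product: 13 (3-methylbut-3-en-1-yl)magnesium bromide (THF solution, used directly)
Conditions: Mg turnings (I2-activated), THF, 35 °C
Reagents that add atoms: magnesium, [Mg]
Why: Magnesium insertion into a primary homoallylic bromide gives a stable Grignard reagent.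

Step 9
Reactants: 11 methyl (4R,5E,7S)-7-(tert-butyldimethylsilyloxy)-6-methyl-4-(triethylsilyloxy)deca-5,9-dien-2-ynoate; 13 (3-methylbut-3-en-1-yl)magnesium bromide
Product: 16 methyl (2E,4R,5E,7S)-7-(tert-butyldimethylsilyloxy)-2-iodo-6-methyl-3-(3-methylbut-3-en-1-yl)-4-(triethylsilyloxy)deca-2,5,9-trienoate, via magnesium bis(3-methylbut-3-enyl)cuprate 14 (not isolated), via alkenylcuprate adduct 15 (not isolated)
Conditions: 13 (4 equiv), CuBr·SMe2 (2 equiv), THF, −40 °C; 11, −78 °C, 1 h; I2 (4 equiv), −78 → −40 °C; aq Na2S2O3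
Reagents that add atoms: iodine, II
Why: syn-Carbocupration of the ynoate (conjugate addition of a Normant cuprate) forms the C7–C8 bond, and iodinolysis of the alkenylcuprate at −78 °C with retention puts iodine cis to the new chain and the ester cis to C6.

Step 10
Reactants: 16 methyl (2E,4R,5E,7S)-7-(tert-butyldimethylsilyloxy)-2-iodo-6-methyl-3-(3-methylbut-3-en-1-yl)-4-(triethylsilyloxy)deca-2,5,9-trienoate
Product: 18 (5R)-5-[(1E,3S)-3-(tert-butyldimethylsilyloxy)-2-methylhexa-1,5-dien-1-yl]-3-iodo-4-(3-methylbut-3-en-1-yl)furan-2(5H)-one, via hydroxy iodo ester 17 (not isolated)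
Conditions: PPTS (0.3 equiv), MeOH, rt; then toluene, 50 °C
Reagents that add atoms: none
Why: Mild acid methanolysis removes only the triethylsilyl ether, and the freed C6 hydroxyl, held cis to the ester, closes the butenolide by transesterification without touching the C6 configuration.

Step 11
Reactants: 18 (5R)-5-[(1E,3S)-3-(tert-butyldimethylsilyloxy)-2-methylhexa-1,5-dien-1-yl]-3-iodo-4-(3-methylbut-3-en-1-yl)furan-2(5H)-one
Product: 19 (3S,6R,1(10)Z,4E)-3-(tert-butyldimethylsilyloxy)-11-iodo-13-norgermacra-1(10),4,7(11)-trien-12,6-olide (ten-membered carbocycle fused at C6–C7 to the iodobutenolide)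
Conditions: second-generation Hoveyda–Grubbs catalyst (10 mol%), 1,4-benzoquinone (20 mol%), toluene (1 mM), 80 °C
Reagents that add atoms: none
Why: Ring-closing metathesis starts at the monosubstituted olefin and closes onto the 1,1-disubstituted one, the butenolide holding both arms on adjacent carbons, and the new trisubstituted olefin is expected to form as the cis (Z) isomer, the less strained one in a ten-membered ring that already holds an E olefin.

Step 12
Reactants: 19 (3S,6R,1(10)Z,4E)-3-(tert-butyldimethylsilyloxy)-11-iodo-13-norgermacra-1(10),4,7(11)-trien-12,6-olide; 20 (tributylstannyl)methanol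
Product: 21 (3S,6R,1(10)Z,4E)-3-(tert-butyldimethylsilyloxy)-13-hydroxygermacra-1(10),4,7(11)-trien-12,6-olide
Conditions: Pd2(dba)3 (5 mol%), AsPh3 (20 mol%), CuI (10 mol%), NMP, 50 °C
Reagents that add atoms: none
Why: Migita–Kosugi–Stille coupling of the electron-poor α-iodobutenolide with the hydroxymethylstannane installs C13 under neutral conditions that spare the epimerisable C6, and it is run after ring closure so that no terminal olefin is left for a Heck cyclisation.

Step 13
Reactants: 21 (3S,6R,1(10)Z,4E)-3-(tert-butyldimethylsilyloxy)-13-hydroxygermacra-1(10),4,7(11)-trien-12,6-olide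
Product: 22 (3S,6R,1(10)Z,4E)-3,13-dihydroxygermacra-1(10),4,7(11)-trien-12,6-olide
Conditions: HF·pyridine, pyridine/THF, 0 °C → rt
Reagents that add atoms: none
Why: Buffered fluoride desilylation frees the secondary alcohol without base, so the butenolide γ-centre C6 is not epimerised.

Step 14
Reactants: 22 (3S,6R,1(10)Z,4E)-3,13-dihydroxygermacra-1(10),4,7(11)-trien-12,6-olide
Product: 23 (3S,6R,1(10)Z,4E)-13-acetoxy-3-hydroxygermacra-1(10),4,7(11)-trien-12,6-olide
Conditions: Novozym 435 (immobilised Candida antarctica lipase B), vinyl acetate (5 equiv), MTBE, 30 °C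
Reagents that add atoms: vinyl acetate, C=COC(C)=O
Why: Lipase-catalysed irreversible transesterification acylates only the unhindered primary C13 hydroxyl, because the secondary C3 hydroxyl carries two large substituents and is a poor substrate for this serine hydrolase, and the neutral medium avoids C6 epimerisation and diacylation.

Step 15
Reactants: 23 (3S,6R,1(10)Z,4E)-13-acetoxy-3-hydroxygermacra-1(10),4,7(11)-trien-12,6-olide
Product: 24 (3S,6R,1(10)Z,4E)-13-acetoxy-3-propanoyloxygermacra-1(10),4,7(11)-trien-12,6-olide (CNP0238103.1)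
Conditions: (EtCO)2O (1.5 equiv), pyridine, DMAP (10 mol%), CH2Cl2, 0 °C
Reagents that add atoms: propanoic anhydride, CCC(=O)OC(=O)CC
Why: DMAP-catalysed acylation of the remaining secondary alcohol proceeds with retention at C3 and gives the target.

## Compound list

1 | 2-(tert-butyldimethylsilyloxy)acetaldehyde | O=CCO[Si](C)(C)C(C)(C)C | starting material
2 | 2-(triphenylphosphoranylidene)propanal | CC(C=O)=P(c1ccccc1)(c1ccccc1)c1ccccc1 | starting material
3 | (2E)-4-(tert-butyldimethylsilyloxy)-2-methylbut-2-enal | O=C/C(C)=C/CO[Si](C)(C)C(C)(C)C | intermediate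
4 | allyltributylstannane | C=CC[Sn](CCCC)(CCCC)CCCC | starting material
5 | (4S,5E)-7-(tert-butyldimethylsilyloxy)-5-methylhepta-1,5-dien-4-ol | C=CC[C@H](O)/C(C)=C/CO[Si](C)(C)C(C)(C)C | intermediate
6 | (4S,5E)-4,7-bis(tert-butyldimethylsilyloxy)-5-methylhepta-1,5-diene | C=CC[C@H](O[Si](C)(C)C(C)(C)C)/C(C)=C/CO[Si](C)(C)C(C)(C)C | intermediate
7 | (2E,4S)-4-(tert-butyldimethylsilyloxy)-3-methylhepta-2,6-dien-1-ol | C=CC[C@H](O[Si](C)(C)C(C)(C)C)/C(C)=C/CO | intermediate
8 | (2E,4S)-4-(tert-butyldimethylsilyloxy)-3-methylhepta-2,6-dienal | C=CC[C@H](O[Si](C)(C)C(C)(C)C)/C(C)=C/C=O | intermediate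
9 | methyl propiolate | C#CC(=O)OC | starting material
10 | methyl (4R,5E,7S)-7-(tert-butyldimethylsilyloxy)-4-hydroxy-6-methyldeca-5,9-dien-2-ynoate | C=CC[C@H](O[Si](C)(C)C(C)(C)C)/C(C)=C/[C@@H](O)C#CC(=O)OC | intermediate
11 | methyl (4R,5E,7S)-7-(tert-butyldimethylsilyloxy)-6-methyl-4-(triethylsilyloxy)deca-5,9-dien-2-ynoate | C=CC[C@H](O[Si](C)(C)C(C)(C)C)/C(C)=C/[C@@H](O[Si](CC)(CC)CC)C#CC(=O)OC | intermediate
12 | 4-bromo-2-methylbut-1-ene | C=C(C)CCBr | starting material
13 | (3-methylbut-3-en-1-yl)magnesium bromide | C=C(C)CC[Mg]Br | intermediate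
14 | magnesium bromide bis(3-methylbut-3-enyl)cuprate (not isolated, step 9) | C=C(C)CC[Cu-]CCC(C)=C.[Mg+]Br | intermediate
15 | alkenylcuprate adduct of 11 and 14, copper on C11 cis to the new C8 chain (not isolated, step 9) | C=C(C)CC/C(=C(\[Cu-]CCC(C)=C)C(=O)OC)[C@H](O[Si](CC)(CC)CC)/C=C(C)/[C@H](CC=C)O[Si](C)(C)C(C)(C)C.[Mg+]Br | intermediate
16 | methyl (2E,4R,5E,7S)-7-(tert-butyldimethylsilyloxy)-2-iodo-6-methyl-3-(3-methylbut-3-en-1-yl)-4-(triethylsilyloxy)deca-2,5,9-trienoate | C=C(C)CC/C(=C(\I)C(=O)OC)[C@H](O[Si](CC)(CC)CC)/C=C(C)/[C@H](CC=C)O[Si](C)(C)C(C)(C)C | intermediate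
17 | methyl (2E,4R,5E,7S)-7-(tert-butyldimethylsilyloxy)-4-hydroxy-2-iodo-6-methyl-3-(3-methylbut-3-en-1-yl)deca-2,5,9-trienoate (not isolated, step 10) | C=C(C)CC/C(=C(\I)C(=O)OC)[C@H](O)/C=C(C)/[C@H](CC=C)O[Si](C)(C)C(C)(C)C | intermediate
18 | (5R)-5-[(1E,3S)-3-(tert-butyldimethylsilyloxy)-2-methylhexa-1,5-dien-1-yl]-3-iodo-4-(3-methylbut-3-en-1-yl)furan-2(5H)-one | C=C(C)CCC1=C(I)C(=O)O[C@@H]1/C=C(C)/[C@H](CC=C)O[Si](C)(C)C(C)(C)C | intermediate
19 | (3S,6R,1(10)Z,4E)-3-(tert-butyldimethylsilyloxy)-11-iodo-13-norgermacra-1(10),4,7(11)-trien-12,6-olide | CC(C)(C)[Si](C)(C)O[C@H]1C/C=C(/C)CCC2=C(I)C(=O)O[C@@H]2/C=C/1C | intermediate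
20 | (tributylstannyl)methanol | OC[Sn](CCCC)(CCCC)CCCC | starting material
21 | (3S,6R,1(10)Z,4E)-3-(tert-butyldimethylsilyloxy)-13-hydroxygermacra-1(10),4,7(11)-trien-12,6-olide | CC(C)(C)[Si](C)(C)O[C@H]1C/C=C(/C)CCC2=C(CO)C(=O)O[C@@H]2/C=C/1C | intermediate
22 | (3S,6R,1(10)Z,4E)-3,13-dihydroxygermacra-1(10),4,7(11)-trien-12,6-olide | O[C@H]1C/C=C(/C)CCC2=C(CO)C(=O)O[C@@H]2/C=C/1C | intermediate
23 | (3S,6R,1(10)Z,4E)-13-acetoxy-3-hydroxygermacra-1(10),4,7(11)-trien-12,6-olide | O[C@H]1C/C=C(/C)CCC2=C(COC(C)=O)C(=O)O[C@@H]2/C=C/1C | intermediate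
24 | (3S,6R,1(10)Z,4E)-13-acetoxy-3-propanoyloxygermacra-1(10),4,7(11)-trien-12,6-olide | CCC(=O)O[C@H]1C/C=C(/C)CCC2=C(COC(C)=O)C(=O)O[C@@H]2/C=C/1C | target

## Step count and risks

Total step count: 15. Longest linear sequence: 14 steps (steps 1–7 and 9–15 from 1); step 8 is a one-step side branch.

Steps most likely to fail:

Step 11 (ring-closing metathesis). A ten-membered ring with a new trisubstituted olefin may oligomerise or give the E ring olefin. The fallback reverses the order of ring formation, carbocycle first and lactone second; it sets out from 16 and comes back at 19. The metathesis is run on the open-chain iodo ester 16 (same catalyst, toluene 1 mM, 80 °C), where the C6 arm is not yet tied into the lactone and the ring strain is different. This gives the carbocycle methyl (2E)-2-iodo-2-[(2R,3E,5S,7Z)-5-(tert-butyldimethylsilyloxy)-4,8-dimethyl-2-(triethylsilyloxy)cyclodeca-3,7-dien-1-ylidene]acetate F1. PPTS in MeOH, then toluene at 50 °C, removes the triethylsilyl group and closes the butenolide to give 19.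

Step 12 (Stille hydroxymethylation). The iodide is tetrasubstituted and hindered, and sp3 transfer from tin is slow. The fallback brings C13 in as carbon monoxide; it sets out from 19 and comes back at 21. Reductive carbonylation of 19 (Pd(PPh3)4, CO 1 atm, Bu3SnH added slowly, THF, 50 °C) gives the C13 aldehyde (3S,6R,1(10)Z,4E)-3-(tert-butyldimethylsilyloxy)-13-oxogermacra-1(10),4,7(11)-trien-12,6-olide F2. Luche reduction (NaBH4, CeCl3·7H2O, MeOH, −78 °C) reduces only the aldehyde and gives 21.

Step 6 (asymmetric alkynylation). Selectivity on a β,β-disubstituted enal is substrate dependent. The fallback sets C6 by asymmetric ketone reduction instead of asymmetric C–C bond formation; it sets out from 8 and comes back at 10. Addition of lithiated 9 (LiN(SiMe3)2, THF, −78 °C) to 8 gives the C4-epimeric alcohols methyl (4RS,5E,7S)-7-(tert-butyldimethylsilyloxy)-4-hydroxy-6-methyldeca-5,9-dien-2-ynoate F3. MnO2 in CH2Cl2 oxidises them to the ynone methyl (5E,7S)-7-(tert-butyldimethylsilyloxy)-6-methyl-4-oxodeca-5,9-dien-2-ynoate F4. Corey–Bakshi–Shibata reduction ((R)-2-methyl-CBS-oxazaborolidine 20 mol%, catecholborane, toluene, −78 °C; the alkynyl group acting as the small substituent) gives 10.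

## Further compounds

F1 | step 11 | methyl (2E)-2-iodo-2-[(2R,3E,5S,7Z)-5-(tert-butyldimethylsilyloxy)-4,8-dimethyl-2-(triethylsilyloxy)cyclodeca-3,7-dien-1-ylidene]acetate | COC(=O)/C(I)=C1/CC/C(C)=C\C[C@H](O[Si](C)(C)C(C)(C)C)/C(C)=C/[C@H]1O[Si](CC)(CC)CC
F2 | step 12 | (3S,6R,1(10)Z,4E)-3-(tert-butyldimethylsilyloxy)-13-oxogermacra-1(10),4,7(11)-trien-12,6-olide | CC(C)(C)[Si](C)(C)O[C@H]1C/C=C(/C)CCC2=C(C=O)C(=O)O[C@@H]2/C=C/1C
F3 | step 6 | methyl (4RS,5E,7S)-7-(tert-butyldimethylsilyloxy)-4-hydroxy-6-methyldeca-5,9-dien-2-ynoate (C4 epimers) | C=CC[C@H](O[Si](C)(C)C(C)(C)C)/C(C)=C/C(O)C#CC(=O)OC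
F4 | step 6 | methyl (5E,7S)-7-(tert-butyldimethylsilyloxy)-6-methyl-4-oxodeca-5,9-dien-2-ynoate | C=CC[C@H](O[Si](C)(C)C(C)(C)C)/C(C)=C/C(=O)C#CC(=O)OC
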